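**Retrosynthetic overview**

- The target comes from quercetin by sulfation of the 3-, 7-, 3'- and 4'-hydroxyls, the 5-OH (hydrogen-bonded to the C4 carbonyl) staying free; quercetin comes from its pentabenzyl ether by hydrogenolysis.
- Ring C of the pentabenzyl ether is cut at O1–C8a and C4–C4a, giving 3,5-bis(benzyloxy)benzyne (ring A, released from a 2-silylaryl triflate) and the enol of a 2-benzyloxy-3-aryl-3-oxopropanoate (O1, C2, C3, C4 and ring B).
- The structural feature used: O1 and C4 sit on the neighbouring ring A carbons C8a and C4a, and the C5 oxygen flanks C4a, so the matching aryne takes an oxygen nucleophile at C8a and carries the carbanion at C4a.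
- Rings A and B are bought as benzene rings; ring C is the only ring formed, in the annulation. The silyl triflate is made from 3,5-bis(benzyloxy)phenol, the keto ester from methyl benzyloxyacetate and 3,4-bis(benzyloxy)benzoic acid.

Key step: step 6

Assumption: the target is drawn as the free tetrakis(hydrogen sulfate). Aryl hydrogen sulfates hydrolyse under their own acidity, so the acid form is released only in the last step by cold cation exchange, and the triethylammonium salt is the storage form.

**Route**

Step 1
Reactants: 1 3,5-bis(benzyloxy)phenol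
Product: 2 3,5-bis(benzyloxy)-2-bromophenol
Conditions: NBS (1.0 equiv), i-Pr2NH (10 mol %), CH2Cl2, −78 → −20 °C
Reagents that add atoms: N-bromosuccinimide, O=C1CCC(=O)N1Br
Why: Electrophilic aromatic bromination in which the amine-derived N-bromo species is held by hydrogen bonding to the phenol OH, so that bromine should enter ortho to OH (C2, equivalent to C6) and not at the more crowded C4 between the two benzyloxy groups, while one equivalent at low temperature limits dibromination.

Step 2
Reactants: 2 3,5-bis(benzyloxy)-2-bromophenol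
Product: 3 [3,5-bis(benzyloxy)-2-bromophenoxy]trimethylsilane
Conditions: HN(SiMe3)2 (1.5 equiv), THF, 70 °C; evaporate, use crude
Reagents that add atoms: hexamethyldisilazane, C[Si](C)(C)N[Si](C)(C)C
Why: O-Silylation of a phenol by hexamethyldisilazane gives only ammonia as by-product, so the moisture-sensitive silyl ether should be obtained clean by evaporation.

Step 3
Reactants: 3 [3,5-bis(benzyloxy)-2-bromophenoxy]trimethylsilane
Product: 6 3,5-bis(benzyloxy)-2-(trimethylsilyl)phenyl trifluoromethanesulfonate, via aryllithium 4 (not isolated), via lithium silylphenoxide 5 (not isolated)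
Conditions: n-BuLi (1.05 equiv), THF, −100 °C; then Tf2O (1.2 equiv), −100 → −78 °C; aq NaHCO3
Reagents that add atoms: trifluoromethanesulfonic anhydride, O=S(=O)(OS(=O)(=O)C(F)(F)F)C(F)(F)F
Why: Bromine–lithium exchange at −100 °C outruns any attack on the benzyl ethers, the aryllithium takes the silyl group from the neighbouring oxygen (retro-Brook 1,3 O→C silyl shift), and the resulting phenoxide is trapped as the triflate, the standard way to a 2-silylaryl triflate aryne precursor.

Step 4
Reactants: 7 3,4-bis(benzyloxy)benzoic acid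
Product: 8 3,4-bis(benzyloxy)benzoyl chloride
Conditions: (COCl)2 (1.5 equiv), DMF (cat.), CH2Cl2, 0 °C → rt; evaporate
Reagents that add atoms: oxalyl chloride, O=C(Cl)C(=O)Cl
Why: Acid chloride formation through the DMF-derived chloroiminium (Vilsmeier-type activation) gives only gaseous by-products and leaves aryl benzyl ethers untouched.

Step 5
Reactants: 9 methyl benzyloxyacetate; 8 3,4-bis(benzyloxy)benzoyl chloride
Product: 12 methyl 2-(benzyloxy)-3-[3,4-bis(benzyloxy)phenyl]-3-hydroxyacrylate (chelated enol of the racemic β-keto ester methyl 2-(benzyloxy)-3-[3,4-bis(benzyloxy)phenyl]-3-oxopropanoate, with which it equilibrates), via lithium ester enolate 10 (not isolated), via lithium ketoester enolate 11 (not isolated)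
Conditions: 9 (2.1 equiv), LiN(SiMe3)2 (2.1 equiv), THF, −78 °C; then 8 (1.0 equiv), −78 → −40 °C; cold 1 M HCl
Reagents that add atoms: none
Why: Crossed Claisen acylation of a preformed lithium ester enolate by an acid chloride, in which the second equivalent of enolate removes the acidic C2 proton of the product and so should stop a second acylation.

Step 6
Reactants: 6 3,5-bis(benzyloxy)-2-(trimethylsilyl)phenyl trifluoromethanesulfonate; 12 methyl 2-(benzyloxy)-3-[3,4-bis(benzyloxy)phenyl]-3-hydroxyacrylate
Product: 16 quercetin pentabenzyl ether (3,5,7-tris(benzyloxy)-2-[3,4-bis(benzyloxy)phenyl]-4H-chromen-4-one), via cesium enolate 13 (not isolated), via dibenzyloxybenzyne 14 (not isolated), via arylcesium adduct 15 (not isolated)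
Conditions: CsF (4 equiv), THF, 65 °C; 6 (1.5 equiv) added over 6 h by syringe pump
Reagents that add atoms: none
Why: Proposed new method: fluoride attacks silicon of 6 and triflate leaves to give aryne 14, fluoride also turns 12 into cesium enolate 13 whose oxygen lies cis to the ester, the enolate oxygen adds to the aryne carbon meta to the benzyloxy group of the future C5 (this carbon becomes C8a) because the developing carbanion then sits next to that inductively withdrawing oxygen (future C4a), and arylcesium 15 attacks the cis ester carbonyl and expels methoxide. The closest known reaction types are the fluoride-induced annulation of arynes with methyl salicylates to xanthones (a salicylate is the benzo-fused form of this enol ester) and the insertion of arynes into the C–O bond of carboxylic acids, whereas open-chain β-keto esters normally add through carbon (acyl-alkylation). Ring C closes by 6-exo-trig acyl substitution, O1–C8a forming first and C4–C4a second. No stereocenter is created. Two selectivities are needed: the aryne regiochemistry, secured by the benzyloxy group at the future C5, and O- over C-arylation, for which the fully substituted, benzyloxy-bearing α-carbon, the loose cesium ion pair and an aprotic solvent that cannot protonate 15 are relied on.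

Step 7
Reactants: 16 quercetin pentabenzyl ether
Product: 17 quercetin (3,5,7,3',4'-pentahydroxyflavone)
Conditions: H2 (1 atm), 10% Pd/C, THF–MeOH 1:1, rt
Reagents that add atoms: none
Why: Catalytic hydrogenolysis of aryl benzyl ethers should free all five hydroxyls, the conjugated C2=C3 bond and the C4 carbonyl of a flavonol not being reduced at 1 atm and room temperature.

Step 8
Reactants: 17 quercetin
Product: 18 tetrakis(triethylammonium) quercetin 3,7,3',4'-tetra-O-sulfate
Conditions: SO3·NEt3 (10 equiv), N,N-dimethylacetamide, 65 °C; precipitate with acetone; Sephadex LH-20 (MeOH–H2O)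
Reagents that add atoms: sulfur trioxide–triethylamine complex, CC[N+](CC)(CC)S(=O)(=O)[O-]
Why: O-Sulfation of phenolic and enolic hydroxyls by a sulfur trioxide–amine complex, in which the 5-OH, locked in a hydrogen bond to the C4 carbonyl, is the least nucleophilic hydroxyl, so that at moderate temperature the reaction should stop at the 3,7,3',4'-tetrasulfate.

Step 9
Reactants: 18 tetrakis(triethylammonium) quercetin 3,7,3',4'-tetra-O-sulfate
Product: 19 quercetin 3,7,3',4'-tetra-O-sulfate (free acid form)
Conditions: Dowex 50W-X8 (H+ form), H2O, 0–5 °C, short contact; freeze-dry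
Reagents that add atoms: none
Why: Cation exchange on a sulfonic acid resin replaces triethylammonium by protons, and cold, brief contact should limit acid-catalysed hydrolysis of the aryl sulfate esters.

**Compound list**

1 | 3,5-bis(benzyloxy)phenol | Oc1cc(OCc2ccccc2)cc(OCc2ccccc2)c1 | starting material
2 | 3,5-bis(benzyloxy)-2-bromophenol | Oc1cc(OCc2ccccc2)cc(OCc2ccccc2)c1Br | intermediate
3 | [3,5-bis(benzyloxy)-2-bromophenoxy]trimethylsilane | C[Si](C)(C)Oc1cc(OCc2ccccc2)cc(OCc2ccccc2)c1Br | intermediate
4 | [2,4-bis(benzyloxy)-6-(trimethylsilyloxy)phenyl]lithium | C[Si](C)(C)Oc1cc(OCc2ccccc2)cc(OCc2ccccc2)c1[Li] | intermediate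
5 | lithium 3,5-bis(benzyloxy)-2-(trimethylsilyl)phenoxide | [Li+].[O-]c1cc(OCc2ccccc2)cc(OCc2ccccc2)c1[Si](C)(C)C | intermediate
6 | 3,5-bis(benzyloxy)-2-(trimethylsilyl)phenyl trifluoromethanesulfonate | C[Si](C)(C)c1c(OCc2ccccc2)cc(OCc2ccccc2)cc1OS(=O)(=O)C(F)(F)F | intermediate
7 | 3,4-bis(benzyloxy)benzoic acid | O=C(O)c1ccc(OCc2ccccc2)c(OCc2ccccc2)c1 | starting material
8 | 3,4-bis(benzyloxy)benzoyl chloride | O=C(Cl)c1ccc(OCc2ccccc2)c(OCc2ccccc2)c1 | intermediate
9 | methyl benzyloxyacetate | COC(=O)COCc1ccccc1 | starting material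
10 | lithium enolate of methyl benzyloxyacetate (chelated, O-lithium cis to benzyloxy) | [Li+].[O-]/C(OC)=C\OCc1ccccc1 | intermediate
11 | lithium enolate of the β-keto ester (enolate oxygen cis to the ester) | [Li+].COC(=O)/C(OCc1ccccc1)=C(\[O-])c1ccc(OCc2ccccc2)c(OCc2ccccc2)c1 | intermediate
12 | methyl 2-(benzyloxy)-3-[3,4-bis(benzyloxy)phenyl]-3-hydroxyacrylate, chelated enol (OH cis to ester) of methyl 2-(benzyloxy)-3-[3,4-bis(benzyloxy)phenyl]-3-oxopropanoate | COC(=O)/C(OCc1ccccc1)=C(\O)c1ccc(OCc2ccccc2)c(OCc2ccccc2)c1 | intermediate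
13 | cesium enolate of 12 (enolate oxygen cis to the ester) | [Cs+].COC(=O)/C(OCc1ccccc1)=C(\[O-])c1ccc(OCc2ccccc2)c(OCc2ccccc2)c1 | intermediate
14 | 3,5-bis(benzyloxy)benzyne (1,2-didehydro-3,5-bis(benzyloxy)benzene) | C1#CC(OCc2ccccc2)=CC(OCc2ccccc2)=C1 | intermediate
15 | arylcesium O-arylation adduct: methyl 2-(benzyloxy)-3-[3,4-bis(benzyloxy)phenyl]-3-[3,5-bis(benzyloxy)-2-cesiophenoxy]acrylate, aryloxy cis to ester | [Cs+].COC(=O)/C(OCc1ccccc1)=C(\Oc1cc(OCc2ccccc2)cc(OCc2ccccc2)[c-]1)c1ccc(OCc2ccccc2)c(OCc2ccccc2)c1 | intermediate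
16 | quercetin pentabenzyl ether | O=c1c(OCc2ccccc2)c(-c2ccc(OCc3ccccc3)c(OCc3ccccc3)c2)oc2cc(OCc3ccccc3)cc(OCc3ccccc3)c12 | intermediate
17 | quercetin | O=c1c(O)c(-c2ccc(O)c(O)c2)oc2cc(O)cc(O)c12 | intermediate
18 | tetrakis(triethylammonium) quercetin 3,7,3',4'-tetra-O-sulfate | O=c1c(OS(=O)(=O)[O-])c(-c2ccc(OS(=O)(=O)[O-])c(OS(=O)(=O)[O-])c2)oc2cc(OS(=O)(=O)[O-])cc(O)c12.CC[NH+](CC)CC.CC[NH+](CC)CC.CC[NH+](CC)CC.CC[NH+](CC)CC | intermediate
19 | quercetin 3,7,3',4'-tetra-O-sulfate | O=c1c(OS(=O)(=O)O)c(-c2ccc(OS(=O)(=O)O)c(OS(=O)(=O)O)c2)oc2cc(OS(=O)(=O)O)cc(O)c12 | target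

**Step count and risks**

Total step count: 9. Longest linear sequence: 7 steps (steps 1, 2, 3, 6, 7, 8, 9).

Steps most likely to fail:

1. Step 6 (key step). The enolate may add to the aryne through its α-carbon and follow the acyl-alkylation path. The arylcesium adduct may also be protonated by unreacted enol before it closes the ring, or O-arylation may occur from an enolate geometry in which the ester cannot be reached. Fallback, from 6 back to 16 by known reactions: aryne 14, released from 6 with CsF in THF at 100–125 °C (sealed) in the presence of commercial benzyloxyacetic acid, should insert into the C–O bond of the acid (carboxylate O-arylation, then acyl shift to the ortho carbanion, with the same regiochemistry as in step 6) to give 2-(benzyloxy)-1-[2,4-bis(benzyloxy)-6-hydroxyphenyl]ethan-1-one F1. Acylation of the phenol with acid chloride 8 (pyridine, DMAP, CH2Cl2) should give 3,5-bis(benzyloxy)-2-[(benzyloxy)acetyl]phenyl 3,4-bis(benzyloxy)benzoate F2. Baker–Venkataraman rearrangement (LiN(SiMe3)2, THF, −78 → 0 °C) should give 2-(benzyloxy)-1-[2,4-bis(benzyloxy)-6-hydroxyphenyl]-3-[3,4-bis(benzyloxy)phenyl]propane-1,3-dione F3. Cyclodehydration (NaOAc, AcOH, 100 °C) should close ring C to 16.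

2. Step 8. Sulfation may stall at the crowded catechol pair or at the 3-position, may run on to the chelated 5-OH, and the anionic products are hard to separate from one another. Fallback, from 17 to 19 through neutral, chromatographable sulfate diesters: 17 with 2,2,2-trichloroethyl chlorosulfate (excess), Et3N and DMAP in THF at 0 °C → rt should give quercetin 3,7,3',4'-tetrakis(2,2,2-trichloroethyl sulfate) F4, purified on silica with its substitution pattern checked before unmasking. Zn dust and HCO2NH4 in MeOH at rt should remove the four trichloroethyl groups by reductive elimination to give tetraammonium quercetin 3,7,3',4'-tetra-O-sulfate F5. The cation exchange of step 9 then gives 19.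

3. Step 1. Bromination may occur para to the hydroxyl (between the two benzyloxy groups) or twice. Fallback, from 1 to 6 by directed ortho metalation instead of electrophilic substitution: 1 with N,N-diethylcarbamoyl chloride and NaH in THF should give 3,5-bis(benzyloxy)phenyl N,N-diethylcarbamate F6. s-BuLi/TMEDA in THF at −78 °C should lithiate the position between the carbamate and a benzyloxy group, the carbamate being the stronger director, to give [2,4-bis(benzyloxy)-6-(diethylcarbamoyloxy)phenyl]lithium F7. Quenching in the flask with Me3SiCl should give 3,5-bis(benzyloxy)-2-(trimethylsilyl)phenyl N,N-diethylcarbamate F8. LiAlH4 in THF (0 °C → rt) should cleave the carbamate to 3,5-bis(benzyloxy)-2-(trimethylsilyl)phenol F9. Tf2O and pyridine in CH2Cl2 at 0 °C then give 6.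

**Further compounds**

F1 | step 6 | 2-(benzyloxy)-1-[2,4-bis(benzyloxy)-6-hydroxyphenyl]ethan-1-one | O=C(COCc1ccccc1)c1c(O)cc(OCc2ccccc2)cc1OCc1ccccc1
F2 | step 6 | 3,5-bis(benzyloxy)-2-[(benzyloxy)acetyl]phenyl 3,4-bis(benzyloxy)benzoate | O=C(COCc1ccccc1)c1c(OC(=O)c2ccc(OCc3ccccc3)c(OCc3ccccc3)c2)cc(OCc2ccccc2)cc1OCc1ccccc1
F3 | step 6 | 2-(benzyloxy)-1-[2,4-bis(benzyloxy)-6-hydroxyphenyl]-3-[3,4-bis(benzyloxy)phenyl]propane-1,3-dione (racemic) | O=C(c1ccc(OCc2ccccc2)c(OCc2ccccc2)c1)C(OCc1ccccc1)C(=O)c1c(O)cc(OCc2ccccc2)cc1OCc1ccccc1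
F4 | step 8 | quercetin 3,7,3',4'-tetrakis(2,2,2-trichloroethyl sulfate) | O=c1c(OS(=O)(=O)OCC(Cl)(Cl)Cl)c(-c2ccc(OS(=O)(=O)OCC(Cl)(Cl)Cl)c(OS(=O)(=O)OCC(Cl)(Cl)Cl)c2)oc2cc(OS(=O)(=O)OCC(Cl)(Cl)Cl)cc(O)c12
F5 | step 8 | tetraammonium quercetin 3,7,3',4'-tetra-O-sulfate | O=c1c(OS(=O)(=O)[O-])c(-c2ccc(OS(=O)(=O)[O-])c(OS(=O)(=O)[O-])c2)oc2cc(OS(=O)(=O)[O-])cc(O)c12.[NH4+].[NH4+].[NH4+].[NH4+]
F6 | step 1 | 3,5-bis(benzyloxy)phenyl N,N-diethylcarbamate | CCN(CC)C(=O)Oc1cc(OCc2ccccc2)cc(OCc2ccccc2)c1
F7 | step 1 | [2,4-bis(benzyloxy)-6-(diethylcarbamoyloxy)phenyl]lithium | CCN(CC)C(=O)Oc1cc(OCc2ccccc2)cc(OCc2ccccc2)c1[Li]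
F8 | step 1 | 3,5-bis(benzyloxy)-2-(trimethylsilyl)phenyl N,N-diethylcarbamate | CCN(CC)C(=O)Oc1cc(OCc2ccccc2)cc(OCc2ccccc2)c1[Si](C)(C)C
F9 | step 1 | 3,5-bis(benzyloxy)-2-(trimethylsilyl)phenol | Oc1cc(OCc2ccccc2)cc(OCc2ccccc2)c1[Si](C)(C)C
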